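The quinone is read as an oxidised 5-alkylresorcinol: ring C-2 (OMe) and C-4 (C=O) are 1,3-related oxygenated carbons with the side chain on C-6. The ring is therefore cut at C5–C6 and C3–C4. An acyclic enone carrying the finished stereocentre, (3E,6R)-6-hydroxyheptadec-3-en-2-one, supplies C-3, C-2, C-1 and C-6; dimethyl malonate supplies C-5 and C-4. In one flask, Michael addition and Claisen closure build the carbocycle, and iodine–methanol aromatises it to a dihydroisocoumarin in which the temporary carboxyl on C-5 dictates which oxygen is methylated. Decarboxylation, para-oxidation (installing the C-1 oxygen) and acetylation complete the route.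

Key step: step 3

Remark: the allylborane of step 1 is taken from the (+)-α-pinene series, assumed here to be the series that delivers allyl to the si face of unbranched aliphatic aldehydes and so gives the (R)-carbinol.

Step 1
Reactants: 1 dodecanal; 2 allylmagnesium bromide
Product: 3 (4R)-pentadec-1-en-4-ol
Conditions: (−)-Ipc2BOMe, 2, Et2O, 0 °C to rt; then 1, −78 °C; then NaOH, H2O2, rt
Reagents that add atoms: none
Why: Brown asymmetric allylboration, in which the B-allyl reagent carrying two isopinocampheyl groups adds through a chair Zimmerman–Traxler transition state to one face of the aldehyde and sets the (4R)-carbinol centre that becomes the acetoxy-bearing carbon of the target.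

Step 2
Reactants: 3 (4R)-pentadec-1-en-4-ol; 4 but-3-en-2-one
Product: 5 (3E,6R)-6-hydroxyheptadec-3-en-2-one
Conditions: 4 (3 equiv), second-generation Hoveyda–Grubbs catalyst (3 mol %), CH2Cl2, 40 °C
Reagents that add atoms: none
Why: Olefin cross-metathesis between a terminal alkene and an electron-poor enone used in excess should be selective for the (E)-cross product and tolerates the free homoallylic hydroxyl, whose stereocentre is not involved.

Step 3
Reactants: 5 (3E,6R)-6-hydroxyheptadec-3-en-2-one; 6 dimethyl malonate
Product: 12 (3R)-8-hydroxy-6-methoxy-3-undecyl-3,4-dihydro-1H-isochromen-1-one, via Michael adduct 7 (not isolated), via dioxo ester 8 (not isolated), via enol ether 9 (not isolated), via iodo keto ester 10 (not isolated), via hydroxy benzoate 11 (not isolated)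
Conditions: NaOMe, MeOH, rt then reflux; then HCl/MeOH to pH 1, I2, reflux; Na2S2O3 work-up
Reagents that add atoms: methanol (CO)
Why: Malonate anion adds 1,4 to the enone (new C-5–C-6 bond of the future quinone ring) and the methyl-ketone enolate of the adduct then attacks one malonate ester in a Claisen (Dieckmann-type) condensation (new C-3–C-4 bond), which is the classical Michael–Claisen annulation of enones with malonates to cyclohexane-1,3-diones. The ring closes in the 6-exo-trig mode by attack of the enolate carbon on the ester carbonyl, driven by formation of the stabilised β-dicarbonyl enolate. The two ring stereocentres created are not controlled and need not be, since both are erased on aromatisation, while the remote (R)-carbinol is not touched. After acidification in the same methanol solution the ring carbonyl remote from the ester forms the vinylogous methyl ester (the carbonyl next to the ester stays a chelated β-keto ester enol), and iodination at the β-keto ester carbon followed by loss of HI aromatises the ring (iodine–methanol aromatisation of cyclohexenone carboxylates), so the enone-derived oxygen becomes OMe and the malonate-derived oxygen stays a free phenol. The step needs 1,4- over 1,2-addition, secured by the soft stabilised nucleophile, and regioselective O-methylation, secured by the ester on C-5; the side-chain hydroxyl can only lactonise with that ester, which leads to the isolated dihydroisocoumarin.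

Step 4
Reactants: 12 (3R)-8-hydroxy-6-methoxy-3-undecyl-3,4-dihydro-1H-isochromen-1-one
Product: 14 3-[(2R)-2-hydroxytridecyl]-5-methoxyphenol, via hydroxy acid 13 (not isolated)
Conditions: KOH, H2O/ethylene glycol, 170 °C; then cold aq. HCl
Reagents that add atoms: none
Why: Hydroxide opens the lactone and the electron-rich, doubly ortho-substituted salicylate should then lose CO2 by ipso-protonation of the phenoxide (reverse Kolbe–Schmitt reaction) while the carboxylate stays ionised and cannot relactonise, the carbinol centre taking no part.

Step 5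
Reactants: 14 3-[(2R)-2-hydroxytridecyl]-5-methoxyphenol
Product: 15 2-[(2R)-2-hydroxytridecyl]-6-methoxycyclohexa-2,5-diene-1,4-dione
Conditions: (KSO3)2NO, KH2PO4 buffer, H2O/acetone, 0 °C to rt
Reagents that add atoms: potassium nitrosodisulfonate, Fremy's salt ([K+].[K+].[O]N(S(=O)(=O)[O-])S(=O)(=O)[O-])
Why: Teuber oxidation, in which one nitrosodisulfonate radical abstracts the phenolic hydrogen and a second traps the phenoxyl radical at the free para position between OMe and the side chain, should give the 2-methoxy-6-alkyl-1,4-benzoquinone as established for simpler 3-methoxy-5-alkylphenols.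

Step 6
Reactants: 15 2-[(2R)-2-hydroxytridecyl]-6-methoxycyclohexa-2,5-diene-1,4-dione
Product: 16 (2R)-1-(5-methoxy-3,6-dioxocyclohexa-1,4-dien-1-yl)tridecan-2-yl acetate
Conditions: Ac2O, pyridine, CH2Cl2, 0 °C to rt
Reagents that add atoms: acetic anhydride (CC(=O)OC(C)=O)
Why: O-Acylation of the secondary alcohol with acetic anhydride and pyridine proceeds with retention at carbon and without acid, which avoids Thiele-type acetoxylation of the quinone.

Compound list
1 | dodecanal | CCCCCCCCCCCC=O | starting material
2 | allylmagnesium bromide | C=CC[Mg]Br | starting material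
3 | (4R)-pentadec-1-en-4-ol | CCCCCCCCCCC[C@@H](O)CC=C | intermediate
4 | but-3-en-2-one (methyl vinyl ketone) | CC(=O)C=C | starting material
5 | (3E,6R)-6-hydroxyheptadec-3-en-2-one | CCCCCCCCCCC[C@@H](O)C/C=C/C(C)=O | intermediate
6 | dimethyl propanedioate (dimethyl malonate) | COC(=O)CC(=O)OC | starting material
7 | dimethyl 2-[(6R)-6-hydroxy-2-oxoheptadecan-4-yl]propanedioate (both C-4 epimers) | CCCCCCCCCCC[C@@H](O)CC(CC(C)=O)C(C(=O)OC)C(=O)OC | intermediate
8 | methyl 6-[(2R)-2-hydroxytridecyl]-2,4-dioxocyclohexane-1-carboxylate (ring epimers, drawn as the diketo tautomer) | CCCCCCCCCCC[C@@H](O)CC1CC(=O)CC(=O)C1C(=O)OC | intermediate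
9 | methyl 6-[(2R)-2-hydroxytridecyl]-4-methoxy-2-oxocyclohex-3-ene-1-carboxylate | CCCCCCCCCCC[C@@H](O)CC1CC(OC)=CC(=O)C1C(=O)OC | intermediate
10 | methyl 6-[(2R)-2-hydroxytridecyl]-1-iodo-4-methoxy-2-oxocyclohex-3-ene-1-carboxylate | CCCCCCCCCCC[C@@H](O)CC1CC(OC)=CC(=O)C1(I)C(=O)OC | intermediate
11 | methyl 2-hydroxy-6-[(2R)-2-hydroxytridecyl]-4-methoxybenzoate | CCCCCCCCCCC[C@@H](O)Cc1cc(OC)cc(O)c1C(=O)OC | intermediate
12 | (3R)-8-hydroxy-6-methoxy-3-undecyl-3,4-dihydro-1H-isochromen-1-one | CCCCCCCCCCC[C@@H]1Cc2cc(OC)cc(O)c2C(=O)O1 | intermediate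
13 | 2-hydroxy-6-[(2R)-2-hydroxytridecyl]-4-methoxybenzoic acid (present as its potassium salt) | CCCCCCCCCCC[C@@H](O)Cc1cc(OC)cc(O)c1C(=O)O | intermediate
14 | 3-[(2R)-2-hydroxytridecyl]-5-methoxyphenol | CCCCCCCCCCC[C@@H](O)Cc1cc(OC)cc(O)c1 | intermediate
15 | 2-[(2R)-2-hydroxytridecyl]-6-methoxycyclohexa-2,5-diene-1,4-dione | CCCCCCCCCCC[C@@H](O)CC1=CC(=O)C=C(OC)C1=O | intermediate
16 | (2R)-1-(5-methoxy-3,6-dioxocyclohexa-1,4-dien-1-yl)tridecan-2-yl acetate | CCCCCCCCCCC[C@H](CC1=CC(=O)C=C(OC)C1=O)OC(C)=O | target

Total step count: 6
Longest linear sequence: 6 steps (from dodecanal)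

Steps most likely to fail

Step 3. What may go wrong: γ-deprotonation of the δ-hydroxy enone with loss of hydroxide to a dienone, or retro-Michael reversal on heating, may outrun the Claisen closure. Fallback: the malonate is delivered intramolecularly. Setting out from 5, acylation of the hydroxyl with methyl 3-chloro-3-oxopropanoate (pyridine, CH2Cl2, 0 °C) should give the mixed malonate (3E,6R)-2-oxoheptadec-3-en-6-yl methyl propanedioate F1. Cs2CO3 in MeCN at rt deprotonates only the malonate and should close the C-5–C-6 bond by 6-exo Michael addition to the δ-lactone methyl (6R)-2-oxo-4-(2-oxopropyl)-6-undecyloxane-3-carboxylate F2. NaOMe in MeOH added to the same flask then closes C-3–C-4 by Claisen attack on the lactone carbonyl to give 8, and acidification and I2 as in step 3 bring the route back at 12.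

Step 4. What may go wrong: decarboxylation may stay incomplete, so that the remaining hydroxy acid relactonises on acidification, or the aryl methyl ether may be cleaved at the temperature needed. Fallback: the carboxyl is removed before aromatisation, at the β-keto ester stage. Setting out from 5, the annulation of step 3 is stopped after acidification and 8 is isolated; MeOH with catalytic TsOH should give 9. LiOH in THF/H2O, then adjustment to pH 4 and gentle warming, should give through the keto acid 6-[(2R)-2-hydroxytridecyl]-4-methoxy-2-oxocyclohex-3-ene-1-carboxylic acid F3 the enone 5-[(2R)-2-hydroxytridecyl]-3-methoxycyclohex-2-en-1-one F4. Kinetic deprotonation (LDA, THF, −78 °C) and PhSeCl should give the selenide 5-[(2R)-2-hydroxytridecyl]-3-methoxy-6-(phenylselanyl)cyclohex-2-en-1-one F5. Oxidation with H2O2, syn-elimination and tautomerisation bring the route back at 14.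

Step 5. What may go wrong: radical attack at an ortho position, over-oxidation, or poor contact between the lipophilic phenol and the aqueous radical salt. Fallback: the quinone is formed last, in a homogeneous organic medium, on the acetate. Setting out from 14, Ac2O and pyridine should give the diacetate 3-[(2R)-2-(acetyloxy)tridecyl]-5-methoxyphenyl acetate F6. Pyrrolidine in CH2Cl2 at 0 °C cleaves only the aryl acetate to (2R)-1-(3-hydroxy-5-methoxyphenyl)tridecan-2-yl acetate F7. O2 with catalytic Co(salen) (N,N′-ethylenebis(salicylideneiminato)cobalt, divalent cobalt) in DMF should oxidise the free para position, and the route comes back at 16 without passing through 15.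

Further compounds
F1 | step 3 | (3E,6R)-2-oxoheptadec-3-en-6-yl methyl propanedioate | CCCCCCCCCCC[C@H](C/C=C/C(C)=O)OC(=O)CC(=O)OC
F2 | step 3 | methyl (6R)-2-oxo-4-(2-oxopropyl)-6-undecyloxane-3-carboxylate | CCCCCCCCCCC[C@@H]1CC(CC(C)=O)C(C(=O)OC)C(=O)O1
F3 | step 4 | 6-[(2R)-2-hydroxytridecyl]-4-methoxy-2-oxocyclohex-3-ene-1-carboxylic acid | CCCCCCCCCCC[C@@H](O)CC1CC(OC)=CC(=O)C1C(=O)O
F4 | step 4 | 5-[(2R)-2-hydroxytridecyl]-3-methoxycyclohex-2-en-1-one | CCCCCCCCCCC[C@@H](O)CC1CC(OC)=CC(=O)C1
F5 | step 4 | 5-[(2R)-2-hydroxytridecyl]-3-methoxy-6-(phenylselanyl)cyclohex-2-en-1-one | CCCCCCCCCCC[C@@H](O)CC1CC(OC)=CC(=O)C1[Se]c1ccccc1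
F6 | step 5 | 3-[(2R)-2-(acetyloxy)tridecyl]-5-methoxyphenyl acetate | CCCCCCCCCCC[C@H](Cc1cc(OC)cc(OC(C)=O)c1)OC(C)=O
F7 | step 5 | (2R)-1-(3-hydroxy-5-methoxyphenyl)tridecan-2-yl acetate | CCCCCCCCCCC[C@H](Cc1cc(OC)cc(O)c1)OC(C)=O
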